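**Retrosynthetic overview**
1. The ester is made last: the 8-OH of guai-1(10)-ene-4,6,8-triol is acylated with silyl-protected 4-hydroxybenzoic acid, then the phenol is unmasked.
2. The seven-membered ring is closed last, by ring-closing metathesis between a methylidene on the cyclopentane (C1) and a methallyl end (C10); this also fixes the tetrasubstituted C1=C10 bond.
3. The C4 carbinol comes from methylcerium addition to a cyclopentanone, anti to the C5 side chain; the five-membered ring is bought as 3-methylcyclopent-2-en-1-one.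
4. The C5–C6 bond comes from a chelation-controlled indium Barbier allylation of a β-hydroxy aldehyde with 3-(bromomethyl)cyclopent-2-en-1-one (attack through C5 leaves the exocyclic methylene).
5. C7 and C8 come from an Evans syn-aldol of an N-isovaleryl oxazolidinone with 3-methylbut-3-enal.

Assumption: positions are given in guaiane numbering (C4 = methyl carbinol, C5 = ring-fusion CH, C6/C7/C8 = CH(OH)/CH(iPr)/CH(O-acyl), C1=C10 = alkene); the acyl oxazolidinone and 4-[(tert-butyldimethylsilyl)oxy]benzoic acid are bought.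

This route is a paper design; none of the steps has been run, and the stereochemical outcomes in steps 6 and 7 are predictions from standard models.

**Step 1**
Reactants: 1 3-methylbut-3-en-1-ol
Product: 2 3-methylbut-3-enal
Conditions: Dess–Martin periodinane, CH2Cl2, 0 °C to 20 °C; filtered solution used at once
Reagents that add atoms: none
Why: Dess–Martin oxidation is neutral and fast, so the primary alcohol gives the β,γ-unsaturated aldehyde without the double bond drifting into conjugation, and no stereocenter is formed.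

**Step 2**
Reactants: 3 (R)-4-benzyl-3-(3-methylbutanoyl)oxazolidin-2-one; 2 3-methylbut-3-enal
Product: 5 (R)-4-benzyl-3-[(2R,3S)-3-hydroxy-5-methyl-2-(propan-2-yl)hex-5-enoyl]oxazolidin-2-one, via Z-boron enolate 4 (not isolated)
Conditions: Bu2BOTf, iPr2NEt, CH2Cl2, −78 °C; then 2, −78 to 0 °C; then pH 7 buffer, MeOH, H2O2
Reagents that add atoms: none
Why: Evans syn-aldol, in which the Z-boron enolate reacts through a Zimmerman–Traxler chair on the face away from the benzyl group of the (R)-auxiliary and so sets C7 and C8 as the syn pair that becomes the trans 7-isopropyl/8-oxygen relation of the ring.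

**Step 3**
Reactants: 5 (R)-4-benzyl-3-[(2R,3S)-3-hydroxy-5-methyl-2-(propan-2-yl)hex-5-enoyl]oxazolidin-2-one
Product: 6 (2S,3S)-5-methyl-2-(propan-2-yl)hex-5-ene-1,3-diol
Conditions: LiBH4, H2O (1 equiv), Et2O, 0 °C
Reagents that add atoms: none
Why: Hydride reduction of the imide carbonyl cleaves the auxiliary to the primary alcohol without touching the two stereocenters or the alkene.

**Step 4**
Reactants: 6 (2S,3S)-5-methyl-2-(propan-2-yl)hex-5-ene-1,3-diol
Product: 7 (2R,3S)-3-hydroxy-5-methyl-2-(propan-2-yl)hex-5-enal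
Conditions: TEMPO (cat.), PhI(OAc)2, CH2Cl2, 20 °C
Reagents that add atoms: none
Why: The TEMPO oxoammonium oxidation takes the primary alcohol in preference to the secondary one under neutral conditions, so the α-stereocenter of the β-hydroxy aldehyde is kept.

**Step 5**
Reactants: 8 3-methylcyclopent-2-en-1-one
Product: 9 3-(bromomethyl)cyclopent-2-en-1-one
Conditions: NBS, AIBN (cat.), PhCF3, 80 °C
Reagents that add atoms: N-bromosuccinimide, O=C1CCC(=O)N1Br
Why: Wohl–Ziegler radical bromination at the exocyclic allylic methyl group gives the allylic bromide, and any ring-brominated isomer is removed by chromatography.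

**Step 6**
Reactants: 7 (2R,3S)-3-hydroxy-5-methyl-2-(propan-2-yl)hex-5-enal; 9 3-(bromomethyl)cyclopent-2-en-1-one
Product: 11 (2S)-2-[(1R,2R,3S)-1,3-dihydroxy-5-methyl-2-(propan-2-yl)hex-5-en-1-yl]-3-methylidenecyclopentan-1-one, via allylindium bromide 10 (not isolated)
Conditions: indium powder, THF/H2O (1:1), 20 °C
Reagents that add atoms: none
Why: Indium Barbier allylation, in which the allylindium attacks through its ring carbon (C5) in a chair transition state while the free β-hydroxyl holds the aldehyde in a six-membered chelate, so the new hydroxyl at C6 is anti to the isopropyl group and 1,3-anti to the C8 hydroxyl, the ring-locked E-type substituent makes C5/C6 anti, the double bond moves out to the exocyclic methylene, and the ketone is left alone because aldehydes react much faster.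

**Step 7**
Reactants: 11 (2S)-2-[(1R,2R,3S)-1,3-dihydroxy-5-methyl-2-(propan-2-yl)hex-5-en-1-yl]-3-methylidenecyclopentan-1-one
Product: 12 (1S,2S)-2-[(1R,2R,3S)-1,3-dihydroxy-5-methyl-2-(propan-2-yl)hex-5-en-1-yl]-1-methyl-3-methylidenecyclopentan-1-ol
Conditions: MeLi, CeCl3, THF, −78 °C
Reagents that add atoms: methyllithium, C[Li]
Why: Organocerium 1,2-addition (weakly basic, so the enolizable β,γ-unsaturated ketone is not deprotonated) brings the methyl group in anti to the C5 side chain and sets C4 with its hydroxyl cis to C6.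

**Step 8**
Reactants: 12 (1S,2S)-2-[(1R,2R,3S)-1,3-dihydroxy-5-methyl-2-(propan-2-yl)hex-5-en-1-yl]-1-methyl-3-methylidenecyclopentan-1-ol
Product: 13 (3S,3aS,4R,5R,6S)-3,8-dimethyl-5-(propan-2-yl)-1,2,3,3a,4,5,6,7-octahydroazulene-3,4,6-triol
Conditions: RuCl2(=CH-C6H4-2-OiPr)[1,3-bis(2-methylphenyl)imidazolidin-2-ylidene] (10 mol %), toluene, 80 °C, argon stream
Reagents that add atoms: none
Why: Ring-closing metathesis of the two 1,1-disubstituted alkenes with the small N-aryl ruthenium carbene made for tetrasubstituted alkenes loses ethene, closes the seven-membered ring and places the double bond at C1=C10 without touching a stereocenter.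

**Step 9**
Reactants: 13 (3S,3aS,4R,5R,6S)-3,8-dimethyl-5-(propan-2-yl)-1,2,3,3a,4,5,6,7-octahydroazulene-3,4,6-triol; 14 4-[(tert-butyldimethylsilyl)oxy]benzoic acid
Product: 16 (3S,3aS,4R,5S,6S)-3,4-dihydroxy-3,8-dimethyl-5-(propan-2-yl)-1,2,3,3a,4,5,6,7-octahydroazulen-6-yl 4-[(tert-butyldimethylsilyl)oxy]benzoate, via O-acylisourea 15 (not isolated)
Conditions: DCC, DMAP (cat.), CH2Cl2, 0 °C
Reagents that add atoms: none
Why: Steglich esterification is site-selective because the 8-hydroxyl is the only unhindered secondary alcohol (the 6-hydroxyl sits between two branched carbons and the 4-hydroxyl is tertiary), and it proceeds with retention at C8.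

**Step 10**
Reactants: 16 (3S,3aS,4R,5S,6S)-3,4-dihydroxy-3,8-dimethyl-5-(propan-2-yl)-1,2,3,3a,4,5,6,7-octahydroazulen-6-yl 4-[(tert-butyldimethylsilyl)oxy]benzoate
Product: 17 (3S,3aS,4R,5S,6S)-3,4-dihydroxy-3,8-dimethyl-5-(propan-2-yl)-1,2,3,3a,4,5,6,7-octahydroazulen-6-yl 4-hydroxybenzoate
Conditions: HF·pyridine, pyridine, THF, 0 °C
Reagents that add atoms: none
Why: Fluoride cleavage of the aryl silyl ether frees the phenol under buffered conditions that leave the benzoate, the tertiary alcohol and the tetrasubstituted alkene untouched.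

**Compound list**
1 | 3-methylbut-3-en-1-ol | C=C(C)CCO | starting material
2 | 3-methylbut-3-enal | C=C(C)CC=O | intermediate
3 | (R)-4-benzyl-3-(3-methylbutanoyl)oxazolidin-2-one | O=C1OC[C@@H](Cc2ccccc2)N1C(=O)CC(C)C | starting material
4 | (R)-4-benzyl-3-[(Z)-1-[(dibutylboranyl)oxy]-3-methylbut-1-en-1-yl]oxazolidin-2-one (Z-boron enolate) | O=C1OC[C@@H](Cc2ccccc2)N1/C(OB(CCCC)CCCC)=C/C(C)C | intermediate
5 | (R)-4-benzyl-3-[(2R,3S)-3-hydroxy-5-methyl-2-(propan-2-yl)hex-5-enoyl]oxazolidin-2-one | O=C1OC[C@@H](Cc2ccccc2)N1C(=O)[C@H](C(C)C)[C@@H](O)CC(C)=C | intermediate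
6 | (2S,3S)-5-methyl-2-(propan-2-yl)hex-5-ene-1,3-diol | OC[C@H](C(C)C)[C@@H](O)CC(C)=C | intermediate
7 | (2R,3S)-3-hydroxy-5-methyl-2-(propan-2-yl)hex-5-enal | O=C[C@H](C(C)C)[C@@H](O)CC(C)=C | intermediate
8 | 3-methylcyclopent-2-en-1-one | CC1=CC(=O)CC1 | starting material
9 | 3-(bromomethyl)cyclopent-2-en-1-one | BrCC1=CC(=O)CC1 | intermediate
10 | [(3-oxocyclopent-1-en-1-yl)methyl]indium dibromide (monomeric drawing of the allylindium reagent) | O=C1CCC(C[In](Br)Br)=C1 | intermediate
11 | (2S)-2-[(1R,2R,3S)-1,3-dihydroxy-5-methyl-2-(propan-2-yl)hex-5-en-1-yl]-3-methylidenecyclopentan-1-one | C=C1CCC(=O)[C@@H]1[C@H](O)[C@H](C(C)C)[C@@H](O)CC(C)=C | intermediate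
12 | (1S,2S)-2-[(1R,2R,3S)-1,3-dihydroxy-5-methyl-2-(propan-2-yl)hex-5-en-1-yl]-1-methyl-3-methylidenecyclopentan-1-ol | C=C1CC[C@](C)(O)[C@@H]1[C@H](O)[C@H](C(C)C)[C@@H](O)CC(C)=C | intermediate
13 | (3S,3aS,4R,5R,6S)-3,8-dimethyl-5-(propan-2-yl)-1,2,3,3a,4,5,6,7-octahydroazulene-3,4,6-triol | CC1=C2CC[C@](C)(O)[C@@H]2[C@H](O)[C@H](C(C)C)[C@@H](O)C1 | intermediate
14 | 4-[(tert-butyldimethylsilyl)oxy]benzoic acid | CC(C)(C)[Si](C)(C)Oc1ccc(cc1)C(O)=O | starting material
15 | O-acylisourea from 14 and DCC | CC(C)(C)[Si](C)(C)Oc1ccc(cc1)C(=O)OC(=NC1CCCCC1)NC1CCCCC1 | intermediate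
16 | (3S,3aS,4R,5S,6S)-3,4-dihydroxy-3,8-dimethyl-5-(propan-2-yl)-1,2,3,3a,4,5,6,7-octahydroazulen-6-yl 4-[(tert-butyldimethylsilyl)oxy]benzoate | CC1=C2CC[C@](C)(O)[C@@H]2[C@H](O)[C@H](C(C)C)[C@@H](OC(=O)c2ccc(O[Si](C)(C)C(C)(C)C)cc2)C1 | intermediate
17 | (3S,3aS,4R,5S,6S)-3,4-dihydroxy-3,8-dimethyl-5-(propan-2-yl)-1,2,3,3a,4,5,6,7-octahydroazulen-6-yl 4-hydroxybenzoate | CC1=C2CC[C@](C)(O)[C@@H]2[C@H](O)[C@H](C(C)C)[C@@H](OC(=O)c2ccc(O)cc2)C1 | target

**Totals**
Total step count: 10.
Longest linear sequence: 9 steps (steps 1, 2, 3, 4, 6, 7, 8, 9, 10); step 5 is the side branch.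

**The three steps most likely to fail**

Step 6 (indium allylation). The aqueous, Lewis-acidic medium may isomerise the β,γ-unsaturated ketone, and the chelate-plus-chair model may not give clean anti,anti selectivity. The fallback sets out from 7 and 9 and comes back at 11; it changes the metal to boron and the source of facial control from chelation to a chiral catalyst. Bromide 9 is borylated (B2pin2, Pd2(dba)3 (cat.), toluene) to 3-[(4,4,5,5-tetramethyl-1,3,2-dioxaborolan-2-yl)methyl]cyclopent-2-en-1-one F1. Aldehyde 7 is silylated (Et3SiOTf, 2,6-lutidine) to (2R,3S)-5-methyl-2-(propan-2-yl)-3-[(triethylsilyl)oxy]hex-5-enal F2. The two are joined under anhydrous conditions by allylboration catalysed by the chiral phosphoric acid 3,3′-bis(2,4,6-triisopropylphenyl)-1,1′-binaphthyl-2,2′-diyl hydrogen phosphate, using the enantiomer that sends the allyl group to the Si face of the aldehyde. The closed chair keeps C5/C6 anti and gives (2S)-2-[(1R,2S,3S)-1-hydroxy-5-methyl-2-(propan-2-yl)-3-[(triethylsilyl)oxy]hex-5-en-1-yl]-3-methylidenecyclopentan-1-one F3. HF·pyridine then removes the silyl group to give 11.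

Step 8 (metathesis to a tetrasubstituted alkene in a seven-membered ring). Two 1,1-disubstituted alkenes next to a branched centre may react slowly or isomerise. The fallback sets out from 12 and comes back at 13; it replaces metathesis by carbonyl coupling. All three hydroxyls are silylated (Et3SiOTf, 2,6-lutidine) to the tris(triethylsilyl) ether of 12 F4. Ozonolysis of both methylidene groups (O3, CH2Cl2, −78 °C; then PPh3) gives the silylated 1,7-diketone F5. Intramolecular McMurry coupling with low-valent titanium (TiCl3(DME)1.5, Zn–Cu couple, DME, reflux) closes the ring to the tris(triethylsilyl) ether of 13 F6 with the same C1=C10 bond. HF·pyridine then gives 13.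

Step 9 (site-selective acylation). If the 6-hydroxyl competes with the 8-hydroxyl, the fallback sets out from 13 and comes back at 17; it replaces steric selectivity by protection. The 4- and 6-hydroxyls, which lie on the same face, are tied together with tBu2Si(OTf)2 and 2,6-lutidine as the cyclic 4,6-O-di-tert-butylsilylene of 13 F7; the 8-hydroxyl is trans to the 6-hydroxyl and cannot bridge. The only free hydroxyl is then esterified with 14 (DCC, DMAP) to give the 8-O-[4-(tert-butyldimethylsilyloxy)benzoyl] silylene F8. HF·pyridine removes both silicon groups and gives 17 directly.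

**Further compounds**
F1 | step 6 | 3-[(4,4,5,5-tetramethyl-1,3,2-dioxaborolan-2-yl)methyl]cyclopent-2-en-1-one | O=C1CCC(CB2OC(C)(C)C(C)(C)O2)=C1
F2 | step 6 | (2R,3S)-5-methyl-2-(propan-2-yl)-3-[(triethylsilyl)oxy]hex-5-enal | O=C[C@H](C(C)C)[C@@H](O[Si](CC)(CC)CC)CC(C)=C
F3 | step 6 | (2S)-2-[(1R,2S,3S)-1-hydroxy-5-methyl-2-(propan-2-yl)-3-[(triethylsilyl)oxy]hex-5-en-1-yl]-3-methylidenecyclopentan-1-one | C=C1CCC(=O)[C@@H]1[C@H](O)[C@H](C(C)C)[C@@H](O[Si](CC)(CC)CC)CC(C)=C
F4 | step 8 | tris(triethylsilyl) ether of 12 | C=C1CC[C@](C)(O[Si](CC)(CC)CC)[C@@H]1[C@H](O[Si](CC)(CC)CC)[C@H](C(C)C)[C@@H](O[Si](CC)(CC)CC)CC(C)=C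
F5 | step 8 | silylated 1,7-diketone (both methylidene groups of F4 replaced by oxo) | O=C1CC[C@](C)(O[Si](CC)(CC)CC)[C@@H]1[C@H](O[Si](CC)(CC)CC)[C@H](C(C)C)[C@@H](O[Si](CC)(CC)CC)CC(C)=O
F6 | step 8 | tris(triethylsilyl) ether of 13 | CC1=C2CC[C@](C)(O[Si](CC)(CC)CC)[C@@H]2[C@H](O[Si](CC)(CC)CC)[C@H](C(C)C)[C@@H](O[Si](CC)(CC)CC)C1
F7 | step 9 | cyclic 4,6-O-di-tert-butylsilylene of 13 | CC1=C2CC[C@](C)(O3)[C@@H]2[C@H](O[Si]3(C(C)(C)C)C(C)(C)C)[C@H](C(C)C)[C@@H](O)C1
F8 | step 9 | 8-O-[4-(tert-butyldimethylsilyloxy)benzoyl] derivative of F7 | CC1=C2CC[C@](C)(O3)[C@@H]2[C@H](O[Si]3(C(C)(C)C)C(C)(C)C)[C@H](C(C)C)[C@@H](OC(=O)c2ccc(O[Si](C)(C)C(C)(C)C)cc2)C1
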